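Per equivalent of incoming ligand charged, I ask how far ln S falls at a fixed concentration times time, where S is the percentage of the charge still present as starting complex; this step is what I reckon with.

| setting | summer | midnight | dusk | flask |
|---|---|---|---|---|
| starting complex | 0.10 M | 0.10 M | 0.15 M | 0.10 M |
| incoming ligand | 1 equiv | 4 equiv | 2 equiv | 2.00 equiv |
| remark | run made earlier | run made earlier | run made earlier |  |
| time |  |  |  | 5.0 h |

- summer (time / h: complex with two exchanged / %, starting complex / %): 1.33: 21.9, 37.7; 2.50: 25.0, 33.8; 4.00: 26.2, 32.6; 5.00: 26.5, 31.1; 6.00: 26.8, 31.6
- midnight (time / h: complex with two exchanged / %, starting complex / %): 0.500: 30.6, 23.5; 1.50: 20.8, 11.1; 3.00: 10.4, 3.6; 4.00: 6.4, 3.2; 6.00: 3.7, 1.3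
- dusk (time / h: complex with two exchanged / %, starting complex / %): 0.500: 27.8, 32.0; 0.833: 29.7, 25.5; 1.50: 29.2, 20.7; 3.00: 26.0, 16.1; 6.00: 24.4, 14.2

(standard deviation of a reading: 0.5 percentage points)

- candidate steps: starting complex + incoming ligand -> leaving ligand + complex with one exchanged; complex with one exchanged + incoming ligand -> leaving ligand + complex with two exchanged; complex with two exchanged + incoming ligand -> leaving ligand + complex with three exchanged; complex with two exchanged + incoming ligand -> over-reaction product; starting complex <-> dormant form

* equivalents of incoming ligand to starting complex, everything else as given, that leave most complex with two exchanged at 5.0 h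
* the amount of complex with two exchanged then, in percent of the starting complex charged
* the amount of complex with two exchanged with the amounts as given

Time comes first, and by hand I expect little from it late on: in the summer run, complex with two exchanged goes from 26.2% at 4.00 h to 26.8% at 6.00 h. Concentration comes next: the candidate steps using ligand are bimolecular, so at equal equivalents I take concentration times time as the clock, and the flask's 5.0 h matches 3.33 h in the dusk run, whose readings either side hold 26.0% and 24.4% of complex with two exchanged. Equivalents come last: S is 31.1% in summer at 5.00 h and 16.1% at dusk's nearest reading, 3.00 h, which falls short of that match, so my ligand step, the fall of ln S per equivalent charged, is by this reading λ = 0.658 equiv⁻¹. The highest reading of complex with two exchanged, 30.6% in the midnight run, stands at S = 23.5%, so by my reckoning λ puts the best charge at 1.43 equiv.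

The forecast gives 1.4 equiv, 30.2% there and 25.7% as charged, holding that “two-exchanged follows remaining starting complex on one curve”; its 25.7% lies between dusk's two readings, so it interpolates within the runs.

The flask gives 25.8% as charged, and 28.8% at 1.42 equiv. At 5.00 h in the flask as charged, the incoming ligand, the limiting reagent here, has 7.2% of its charge left. From summer's S, λ gives 23.6% at that best charge, where the flask so charged holds 24.4%.

    starting complex + incoming ligand → leaving ligand + complex with one exchanged (k = 0.120 L mol⁻¹ min⁻¹)
    complex with one exchanged + incoming ligand → leaving ligand + complex with two exchanged (k = 1.20 L mol⁻¹ min⁻¹)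
    complex with two exchanged + incoming ligand → leaving ligand + complex with three exchanged (k = 0.0640 L mol⁻¹ min⁻¹)
    complex with two exchanged + incoming ligand → over-reaction product (k = 0.0420 L mol⁻¹ min⁻¹)
    starting complex ⇌ dormant form (K = 0.770, k = 0.0320 min⁻¹)

For a neighbour flask, the same flask charged with 0.800 equiv of incoming ligand, λ gives S = 35.5%; computed, that neighbour holds 35.9% of starting complex and 23.9% of complex with two exchanged.

All runs come from a simulation for substances that don't exist; the scatter is artificial.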